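**Strategy.** Ring C of the upper unit (O1, C2, C3, C4, C4a, C8a) is an α-ketol at the dihydroflavonol level, C3(OH)–C4(=O). Its isomer is a tertiary α-hydroxy aldehyde on a 2,3-dihydrobenzofuran whose five-membered ring holds O1, C2, C4, C4a and C8a, with C3 as an exocyclic formyl group. An α-ketol rearrangement shifts C2 from C4 to C3: one operation enlarges the ring to six members, sets the 2,3-trans C3 stereocentre and unveils the C4 ketone which, once reduced, is the leaving group for the 4→8 coupling with epicatechin. The precursor comes from an enantioselective carbene C–H insertion that sets C2, then enolate hydroxylation and partial reduction.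

Key step: step 7

Abbreviations in names: TBB = 3,4,5-tris(benzyloxy)benzyl, (BnO)3C6H2CH2–; TBP = 3,4,5-tris(benzyloxy)phenyl. The TBB groups come from commercial 3,4,5-tris(benzyloxy)benzyl alcohol, used as the alkylating reagent in step 1; three molecules of it enter the product and each is listed there.

Assumption: the divalent rhodium carboxylate Rh2(PTTL)4 (PTTL = N-phthaloyl-tert-leucinate) is taken to control the configuration of 7, by analogy with simpler 2-benzyloxyphenyl diazoacetates; the catalyst enantiomer used is the one that gives the (2S) configuration drawn.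

**Step 1**
Reactants: 1 phloroglucinol
Product: 2 1,3,5-tris(TBB-oxy)benzene
Conditions: 3,4,5-tris(benzyloxy)benzyl alcohol (3.3 equiv), PPh3, DIAD, THF, 0 °C → rt
Reagents that add atoms: 3,4,5-tris(benzyloxy)benzyl alcohol (first of three equivalents), OCc1cc(OCc2ccccc2)c(OCc2ccccc2)c(OCc2ccccc2)c1; 3,4,5-tris(benzyloxy)benzyl alcohol (second equivalent), OCc1cc(OCc2ccccc2)c(OCc2ccccc2)c(OCc2ccccc2)c1; 3,4,5-tris(benzyloxy)benzyl alcohol (third equivalent), OCc1cc(OCc2ccccc2)c(OCc2ccccc2)c(OCc2ccccc2)c1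
Why: Threefold Mitsunobu etherification, one molecule of the benzylic alcohol per phenolic oxygen, alkylates under neutral conditions and so avoids the C-benzylation that phloroglucinol suffers under basic Williamson conditions; no stereocentre is formed.

**Step 2**
Reactants: 2 1,3,5-tris(TBB-oxy)benzene
Product: 4 methyl 2-oxo-2-[2,4,6-tris(TBB-oxy)phenyl]acetate, via aroylformyl chloride 3 (not isolated)
Conditions: (COCl)2, CH2Cl2, 0 °C → rt; then MeOH, pyridine, 0 °C
Reagents that add atoms: oxalyl chloride, O=C(Cl)C(=O)Cl; methanol, CO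
Why: Friedel–Crafts acylation without Lewis acid should touch only the 1,3,5-trioxygenated ring (three equivalent positions, each ortho/ortho/para to oxygen), sparing the less activated 1,2,3-trioxygenated rings and the benzyl ethers, and the acid chloride is esterified in the same flask.

**Step 3**
Reactants: 4 methyl 2-oxo-2-[2,4,6-tris(TBB-oxy)phenyl]acetate
Product: 6 methyl 2-diazo-2-[2,4,6-tris(TBB-oxy)phenyl]acetate, via tosylhydrazone 5 (not isolated)
Conditions: TsNHNH2, cat. TsOH, toluene, 70 °C; then DBU, CH2Cl2, rt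
Reagents that add atoms: p-toluenesulfonyl hydrazide, Cc1ccc(cc1)S(=O)(=O)NN
Why: Condensation to the tosylhydrazone and base-induced loss of sulfinate (Bamford–Stevens-type elimination) should give the ester-stabilised aryl diazoacetate.

**Step 4**
Reactants: 6 methyl 2-diazo-2-[2,4,6-tris(TBB-oxy)phenyl]acetate
Product: 7 methyl (2S,3R)-2-TBP-4,6-bis(TBB-oxy)-2,3-dihydrobenzofuran-3-carboxylate (2,3-cis)
Conditions: Rh2(PTTL)4 (1 mol %, whichever enantiomer leads to the (2S) product), toluene, −60 → 0 °C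
Reagents that add atoms: none
Why: Enantioselective intramolecular 1,5 C–H insertion of the rhodium carbene into a benzylic O–CH2 bond; the two ortho ethers are homotopic, so no regiochemical choice arises, and the chiral carboxylate ligands select one enantiotopic hydrogen, which sets C2 (the later C2 of ring C), while the cis ester centre C3 is planarised and re-set in step 5.

**Step 5**
Reactants: 7 methyl (2S,3R)-2-TBP-4,6-bis(TBB-oxy)-2,3-dihydrobenzofuran-3-carboxylate
Product: 9 methyl (2R,3S)-3-hydroxy-2-TBP-4,6-bis(TBB-oxy)-2,3-dihydrobenzofuran-3-carboxylate (3-OH trans to the 2-aryl group), via potassium ester enolate 8 (not isolated)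
Conditions: KN(SiMe3)2, THF, −78 °C; then 2-(phenylsulfonyl)-3-phenyloxaziridine, −78 °C; aq. NH4Cl
Reagents that add atoms: 2-(phenylsulfonyl)-3-phenyloxaziridine, O=S(=O)(c1ccccc1)N1OC1c1ccccc1
Why: Electrophilic α-hydroxylation of the ester enolate (Davis oxidation), which at −78 °C should not expel the ring aryloxide because the C2–O bond lies in the nodal plane of the enolate (reverse of a 5-endo-trig closure); the oxidant approaches the face anti to the C2 aryl group and so sets the C3 hydroxyl trans to it, the arrangement that the chelate-controlled shift of step 7 turns directly into the 2,3-trans ketol.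

**Step 6**
Reactants: 9 methyl (2R,3S)-3-hydroxy-2-TBP-4,6-bis(TBB-oxy)-2,3-dihydrobenzofuran-3-carboxylate
Product: 10 (2R,3S)-3-hydroxy-2-TBP-4,6-bis(TBB-oxy)-2,3-dihydrobenzofuran-3-carbaldehyde
Conditions: iBu2AlH (2.5 equiv), CH2Cl2, −78 °C; MeOH, then aq. KNaC4H4O6
Reagents that add atoms: none
Why: Partial ester reduction; the aluminium alkoxide formed first from the tertiary hydroxyl chelates and stabilises the tetrahedral intermediate at −78 °C, so the aldehyde is released only on work-up.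

**Step 7**
Reactants: 10 (2R,3S)-3-hydroxy-2-TBP-4,6-bis(TBB-oxy)-2,3-dihydrobenzofuran-3-carbaldehyde
Product: 12 (2R,3R)-3-hydroxy-2-TBP-5,7-bis(TBB-oxy)chroman-4-one (2,3-trans), via chloro(methyl)aluminium alkoxide 11 (not isolated)
Conditions: Me2AlCl (1.1 equiv), CH2Cl2, −78 → 0 °C; aq. KNaC4H4O6
Reagents that add atoms: none
Why: α-Ketol (acyloin) rearrangement: Me2AlCl turns the hydroxyl into an aluminium alkoxide that chelates the formyl oxygen, and the push of the alkoxide with the pull of the activated C=O drives a suprafacial 1,2-shift of the ring carbon C2 (α-aryloxy, benzylic) from the carbinol carbon to the formyl carbon, so the carbinol carbon becomes the C4 ketone and the formyl carbon becomes C3–OH. The closest known reactions are the α-ketol ring enlargements of 1-hydroxycycloalkanecarbaldehydes and the D-homoannulation of 17-hydroxy-20-oxo steroids. The six-membered ring is not closed by a new bond from a chain but arises by migration of the C2–C4 ring bond to the exocyclic carbon (five to six members, so no exo or endo mode applies). C2 migrates with retention and keeps the configuration from step 4; the new centre C3 is fixed by the syn-periplanar O–C–C=O chelate, which delivers C2 to the formyl face that places the hydroxyl trans to the aryl group, and this diequatorial isomer is also the thermodynamic one, reachable from any cis product through the enediolate. The step needs migration of C2 and not of the ring A carbon: the shifts are reversible and the aryl ketone conjugated with the trioxygenated ring A is the thermodynamic sink, while the aluminium alkoxide suppresses acid-type dehydration to the aromatic benzofuran.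

**Step 8**
Reactants: 12 (2R,3R)-3-hydroxy-2-TBP-5,7-bis(TBB-oxy)chroman-4-one
Product: 13 (2R,3S,4R)-2-TBP-5,7-bis(TBB-oxy)chromane-3,4-diol (2,3-trans, 3,4-trans)
Conditions: NaBH4, THF/MeOH, 0 °C
Reagents that add atoms: none
Why: Carbonyl reduction with axial hydride delivery should give the 3,4-trans diol; the C4 configuration is inconsequential because C4 is ionised in step 10.

**Step 9**
Reactants: 14 (−)-epicatechin
Product: 15 5,7,3',4'-tetra-O-benzyl-(−)-epicatechin
Conditions: BnBr (4.2 equiv), K2CO3, DMF, −20 °C → rt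
Reagents that add atoms: benzyl bromide (first of four equivalents), BrCc1ccccc1; benzyl bromide (second equivalent), BrCc1ccccc1; benzyl bromide (third equivalent), BrCc1ccccc1; benzyl bromide (fourth equivalent), BrCc1ccccc1
Why: Williamson etherification of the four phenolic hydroxyls (the aliphatic 3-OH is not deprotonated by K2CO3); both stereocentres come from the chiral pool and are untouched at low temperature.

**Step 10**
Reactants: 13 (2R,3S,4R)-2-TBP-5,7-bis(TBB-oxy)chromane-3,4-diol; 15 5,7,3',4'-tetra-O-benzyl-(−)-epicatechin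
Product: 16 protected gallocatechin-(4α→8)-epicatechin: upper unit (2R,3S,4S) with 5,7-bis(TBB-oxy) and TBP, lower unit (2R,3R) tetra-O-benzyl, both 3-OH free
Conditions: 15 (3 equiv), Me3SiOTf (0.2 equiv), 4 Å molecular sieves, CH2Cl2, −78 → −30 °C
Reagents that add atoms: none
Why: Acid-mediated Friedel–Crafts benzylation: ionisation of the C4 hydroxyl gives the ring-A-stabilised C4 cation, which C8 of 15 (the most nucleophilic, least hindered position; excess suppresses oligomers) attacks anti to the C3 hydroxyl, setting C4 (S) 3,4-trans as is general for 2,3-trans flavan electrophiles.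

**Step 11**
Reactants: 16 protected gallocatechin-(4α→8)-epicatechin
Product: 17 gallocatechin-(4α→8)-epicatechin (target)
Conditions: H2 (1 atm), Pd(OH)2/C, THF/MeOH/H2O, rt
Reagents that add atoms: none
Why: Hydrogenolysis cleaves all fifteen benzylic C–O bonds (thirteen benzyl ethers and the two TBB aryl ethers) without touching the interflavan C–C bond or any stereocentre.

**Compound list**

1 | phloroglucinol | Oc1cc(O)cc(O)c1 | starting material
2 | 1,3,5-tris(TBB-oxy)benzene | c1c(OCc3cc(OCc4ccccc4)c(OCc4ccccc4)c(OCc4ccccc4)c3)cc(OCc3cc(OCc4ccccc4)c(OCc4ccccc4)c(OCc4ccccc4)c3)cc1OCc3cc(OCc4ccccc4)c(OCc4ccccc4)c(OCc4ccccc4)c3 | intermediate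
3 | 2-oxo-2-[2,4,6-tris(TBB-oxy)phenyl]acetyl chloride | O=C(Cl)C(=O)c1c(OCc3cc(OCc4ccccc4)c(OCc4ccccc4)c(OCc4ccccc4)c3)cc(OCc3cc(OCc4ccccc4)c(OCc4ccccc4)c(OCc4ccccc4)c3)cc1OCc3cc(OCc4ccccc4)c(OCc4ccccc4)c(OCc4ccccc4)c3 | intermediate (not isolated)
4 | methyl 2-oxo-2-[2,4,6-tris(TBB-oxy)phenyl]acetate | COC(=O)C(=O)c1c(OCc3cc(OCc4ccccc4)c(OCc4ccccc4)c(OCc4ccccc4)c3)cc(OCc3cc(OCc4ccccc4)c(OCc4ccccc4)c(OCc4ccccc4)c3)cc1OCc3cc(OCc4ccccc4)c(OCc4ccccc4)c(OCc4ccccc4)c3 | intermediate
5 | methyl 2-(tosylhydrazono)-2-[2,4,6-tris(TBB-oxy)phenyl]acetate | COC(=O)C(=NNS(=O)(=O)c5ccc(C)cc5)c1c(OCc3cc(OCc4ccccc4)c(OCc4ccccc4)c(OCc4ccccc4)c3)cc(OCc3cc(OCc4ccccc4)c(OCc4ccccc4)c(OCc4ccccc4)c3)cc1OCc3cc(OCc4ccccc4)c(OCc4ccccc4)c(OCc4ccccc4)c3 | intermediate (not isolated)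
6 | methyl 2-diazo-2-[2,4,6-tris(TBB-oxy)phenyl]acetate | COC(=O)C(=[N+]=[N-])c1c(OCc3cc(OCc4ccccc4)c(OCc4ccccc4)c(OCc4ccccc4)c3)cc(OCc3cc(OCc4ccccc4)c(OCc4ccccc4)c(OCc4ccccc4)c3)cc1OCc3cc(OCc4ccccc4)c(OCc4ccccc4)c(OCc4ccccc4)c3 | intermediate
7 | methyl (2S,3R)-2-TBP-4,6-bis(TBB-oxy)-2,3-dihydrobenzofuran-3-carboxylate | O1[C@H](c3cc(OCc4ccccc4)c(OCc4ccccc4)c(OCc4ccccc4)c3)[C@H](C(=O)OC)c2c(OCc3cc(OCc4ccccc4)c(OCc4ccccc4)c(OCc4ccccc4)c3)cc(OCc3cc(OCc4ccccc4)c(OCc4ccccc4)c(OCc4ccccc4)c3)cc21 | intermediate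
8 | potassium enolate of 7 (C2 as in 7) | O1[C@H](c3cc(OCc4ccccc4)c(OCc4ccccc4)c(OCc4ccccc4)c3)C(=C([O-])OC)c2c(OCc3cc(OCc4ccccc4)c(OCc4ccccc4)c(OCc4ccccc4)c3)cc(OCc3cc(OCc4ccccc4)c(OCc4ccccc4)c(OCc4ccccc4)c3)cc21.[K+] | intermediate (not isolated)
9 | methyl (2R,3S)-3-hydroxy-2-TBP-4,6-bis(TBB-oxy)-2,3-dihydrobenzofuran-3-carboxylate | O1[C@H](c3cc(OCc4ccccc4)c(OCc4ccccc4)c(OCc4ccccc4)c3)[C@](O)(C(=O)OC)c2c(OCc3cc(OCc4ccccc4)c(OCc4ccccc4)c(OCc4ccccc4)c3)cc(OCc3cc(OCc4ccccc4)c(OCc4ccccc4)c(OCc4ccccc4)c3)cc21 | intermediate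
10 | (2R,3S)-3-hydroxy-2-TBP-4,6-bis(TBB-oxy)-2,3-dihydrobenzofuran-3-carbaldehyde | O1[C@H](c3cc(OCc4ccccc4)c(OCc4ccccc4)c(OCc4ccccc4)c3)[C@](O)(C=O)c2c(OCc3cc(OCc4ccccc4)c(OCc4ccccc4)c(OCc4ccccc4)c3)cc(OCc3cc(OCc4ccccc4)c(OCc4ccccc4)c(OCc4ccccc4)c3)cc21 | intermediate
11 | chloro(methyl)aluminium alkoxide of 10 | O1[C@H](c3cc(OCc4ccccc4)c(OCc4ccccc4)c(OCc4ccccc4)c3)[C@](O[Al](C)Cl)(C=O)c2c(OCc3cc(OCc4ccccc4)c(OCc4ccccc4)c(OCc4ccccc4)c3)cc(OCc3cc(OCc4ccccc4)c(OCc4ccccc4)c(OCc4ccccc4)c3)cc21 | intermediate (not isolated)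
12 | (2R,3R)-3-hydroxy-2-TBP-5,7-bis(TBB-oxy)chroman-4-one | O1[C@H](c3cc(OCc4ccccc4)c(OCc4ccccc4)c(OCc4ccccc4)c3)[C@@H](O)C(=O)c2c(OCc3cc(OCc4ccccc4)c(OCc4ccccc4)c(OCc4ccccc4)c3)cc(OCc3cc(OCc4ccccc4)c(OCc4ccccc4)c(OCc4ccccc4)c3)cc21 | intermediate
13 | (2R,3S,4R)-2-TBP-5,7-bis(TBB-oxy)chromane-3,4-diol | O1[C@H](c3cc(OCc4ccccc4)c(OCc4ccccc4)c(OCc4ccccc4)c3)[C@@H](O)[C@H](O)c2c(OCc3cc(OCc4ccccc4)c(OCc4ccccc4)c(OCc4ccccc4)c3)cc(OCc3cc(OCc4ccccc4)c(OCc4ccccc4)c(OCc4ccccc4)c3)cc21 | intermediate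
14 | (−)-epicatechin, (2R,3R) | Oc1cc(O)c2c(c1)O[C@H](c1ccc(O)c(O)c1)[C@H](O)C2 | starting material
15 | 5,7,3',4'-tetra-O-benzyl-(−)-epicatechin | c1ccccc1COc1cc(OCc3ccccc3)c2c(c1)O[C@H](c1ccc(OCc3ccccc3)c(OCc3ccccc3)c1)[C@H](O)C2 | intermediate
16 | protected gallocatechin-(4α→8)-epicatechin | C(c3cc(OCc4ccccc4)c(OCc4ccccc4)c(OCc4ccccc4)c3)Oc1cc(OCc3cc(OCc4ccccc4)c(OCc4ccccc4)c(OCc4ccccc4)c3)c2c(c1)O[C@H](c1cc(OCc3ccccc3)c(OCc3ccccc3)c(OCc3ccccc3)c1)[C@@H](O)[C@@H]2c1c(OCc3ccccc3)cc(OCc3ccccc3)c2c1O[C@H](c1ccc(OCc3ccccc3)c(OCc3ccccc3)c1)[C@H](O)C2 | intermediate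
17 | gallocatechin-(4α→8)-epicatechin, upper unit (2R,3S,4S), lower unit (2R,3R) | Oc1cc(O)c2c(c1)O[C@H](c1cc(O)c(O)c(O)c1)[C@@H](O)[C@@H]2c1c(O)cc(O)c2c1O[C@H](c1ccc(O)c(O)c1)[C@H](O)C2 | target

**Totals.** Total step count: 11. Longest linear sequence: 10 steps (steps 1–8, 10 and 11); step 9 is the side branch.

**Steps most likely to fail**

Step 7. The 1,2-shift may be outrun by loss of the tertiary hydroxyl with aromatisation to the benzofuran, or migration of the ring A carbon may dominate and erode C2 through enolisation of a chroman-3-one.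

Step 4. The chiral carboxylate catalyst may discriminate poorly between the enantiotopic hydrogens on this doubly ortho-substituted carbene, or carbene dimerisation may compete. The fallback sets out from 4 and comes back at 9, bypassing steps 3 and 5 as well. Irradiation of 4 (about 350 nm, degassed benzene) should trigger a Norrish–Yang photocyclisation: the excited ketone abstracts a δ-hydrogen from an ortho OCH2Ar group and the 1,5-biradical collapses to the racemic 3-hydroxy ester. The diastereomeric pair with the hydroxyl cis to the aryl group, the (2R,3R) epimer F2 and the (2S,3S) epimer F3, is removed on silica. Preparative HPLC on a chiral stationary phase then separates 9 from its (2S,3R) enantiomer F1.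

Step 10. The electrophile may condense with itself, and the product may react on to oligomers. The fallback sets out from 13 and comes back at 17. NBS (2 equiv, CH2Cl2, −78 °C) caps C6 and C8 of ring A to give the 6,8-dibromide F4, which can no longer act as a nucleophile. Equimolar condensation with 15 (Me3SiOTf, CH2Cl2, −78 °C) gives the dibrominated protected dimer F5. Hydrogenolysis (H2, Pd(OH)2/C, Et3N) removes both bromine atoms together with all benzyl-type groups and gives 17.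

**Further compounds**

F1 | step 4 | methyl (2S,3R)-3-hydroxy-2-TBP-4,6-bis(TBB-oxy)-2,3-dihydrobenzofuran-3-carboxylate (enantiomer of 9) | O1[C@@H](c3cc(OCc4ccccc4)c(OCc4ccccc4)c(OCc4ccccc4)c3)[C@@](O)(C(=O)OC)c2c(OCc3cc(OCc4ccccc4)c(OCc4ccccc4)c(OCc4ccccc4)c3)cc(OCc3cc(OCc4ccccc4)c(OCc4ccccc4)c(OCc4ccccc4)c3)cc21
F2 | step 4 | methyl (2R,3R)-3-hydroxy-2-TBP-4,6-bis(TBB-oxy)-2,3-dihydrobenzofuran-3-carboxylate (C3 epimer of 9) | O1[C@H](c3cc(OCc4ccccc4)c(OCc4ccccc4)c(OCc4ccccc4)c3)[C@@](O)(C(=O)OC)c2c(OCc3cc(OCc4ccccc4)c(OCc4ccccc4)c(OCc4ccccc4)c3)cc(OCc3cc(OCc4ccccc4)c(OCc4ccccc4)c(OCc4ccccc4)c3)cc21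
F3 | step 4 | methyl (2S,3S)-3-hydroxy-2-TBP-4,6-bis(TBB-oxy)-2,3-dihydrobenzofuran-3-carboxylate (enantiomer of F2) | O1[C@@H](c3cc(OCc4ccccc4)c(OCc4ccccc4)c(OCc4ccccc4)c3)[C@](O)(C(=O)OC)c2c(OCc3cc(OCc4ccccc4)c(OCc4ccccc4)c(OCc4ccccc4)c3)cc(OCc3cc(OCc4ccccc4)c(OCc4ccccc4)c(OCc4ccccc4)c3)cc21
F4 | step 10 | 6,8-dibromo derivative of 13, (2R,3S,4R) | O1[C@H](c3cc(OCc4ccccc4)c(OCc4ccccc4)c(OCc4ccccc4)c3)[C@@H](O)[C@H](O)c2c(OCc3cc(OCc4ccccc4)c(OCc4ccccc4)c(OCc4ccccc4)c3)c(Br)c(OCc3cc(OCc4ccccc4)c(OCc4ccccc4)c(OCc4ccccc4)c3)c(Br)c21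
F5 | step 10 | 6,8-dibromo derivative of 16 (bromines on ring A of the upper unit; same spatial arrangement at every stereocentre as in 16) | C(c3cc(OCc4ccccc4)c(OCc4ccccc4)c(OCc4ccccc4)c3)Oc1c(Br)c(OCc3cc(OCc4ccccc4)c(OCc4ccccc4)c(OCc4ccccc4)c3)c2c(c1Br)O[C@H](c1cc(OCc3ccccc3)c(OCc3ccccc3)c(OCc3ccccc3)c1)[C@@H](O)[C@@H]2c1c(OCc3ccccc3)cc(OCc3ccccc3)c2c1O[C@H](c1ccc(OCc3ccccc3)c(OCc3ccccc3)c1)[C@H](O)C2
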